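The slowness of this flask is to be read in its free nucleophile, the partner of the electrophile in step 2.

electrophile 0.10 M; nucleophile 0.120 M; free base 0.0800 M; time 50 min

    acid set free → by-product carried off (k1 = 0.0102 s⁻¹)
    electrophile + nucleophile → acid set free + target (k2 = 0.0525 M⁻¹ s⁻¹)
    acid set free + free base ⇌ salt of the base (K3 = 13000 M⁻¹, k3 = 0.251 M⁻¹ s⁻¹)
    nucleophile + acid set free ⇌ protonated nucleophile, settled at all times (K4 = 1380 M⁻¹)
    free base + target → over-reaction product (k5 = 0.00473 M⁻¹ s⁻¹)

- part of the electrophile that has reacted at 50 min
- share of the unused nucleophile that is free and not bound as protonated nucleophile, at 50 min

The equilibrium constant of step 4 times the charged nucleophile is 170, far more than one, so with the charge in place protonated nucleophile outweighs acid set free by that factor. Acid leaves by step 1 and by the forward run of step 3. Take the free base as falling evenly to zero over the run, so its mean is 0.0400 M. The mean pseudo-first-order sink for acid is then 1.21 min⁻¹. If the acid of the electrophile charge leaves within 50 min, mean acid set free is 0.00165 M, and unused nucleophile divides by 3.27.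

Unused nucleophile starts at 0.120 M and stands at 0.0200 M once the electrophile charge has reacted. Its plain middle gives free nucleophile 0.0214 M and an exponent k2·b·t of 3.37. That middle is the weak link, since the electrophile falls early: its half-life by step 2 alone, at the charged concentrations, is 1.8 min, short against 50 min. Its time mean, 0.0287 M, is lower than 0.0500 M. Reforged, free nucleophile is 0.0149 M: the mean free nucleophile, the steady amount that would consume as much electrophile in the time as the real curve does. The reacted part is then 90.4%. At the end, with step 1 as the sink and acid made equal to acid lost, the free share is 49.8%.

The forecast gives 91% and 45%, holding that “the rate is limited by how quickly the acid is removed”. Its second number lies below the reckoning here.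

The flask gives 93.1% and 47.8%, and the forecast stands within its margin. Read back through the exponent, 93.1% means a mean free nucleophile of 0.0170 M, larger than the reckoned amount by a factor 1.14. In the reacted part that gap is worth 2.7 percentage points. The neighbour flask with 0.032 M of free base has a sink of 0.853 min⁻¹ and a divisor of 4.24. Two passes give it a mean of 0.0131 M. Times the same factor, that mean gives 90.5%. The neighbour flask gives 90.9%.

The numbers of this flask are assumed; no experiment stands behind them.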